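The target is what I want from a scarce substrate, and between the winter run and the summer run its fraction of the charge at the last reading falls to half, from 30% to 15%.

| setting | winter | summer | Saturday's | Tuesday's | Friday's | Wednesday's | Monday's |
|---|---|---|---|---|---|---|---|
| substrate | 0.072 M | 0.47 M | 0.20 M | 0.10 M | 0.050 M | 0.15 M | 0.30 M |
| gas phase | 32 mM (held) | 32 mM (held) | 32 mM (held) | 32 mM (held) | 32 mM (held) | 32 mM (held) | 32 mM (held) |
| remark | run made earlier | run made earlier |  |  |  |  |  |
| time |  |  | 80 min | 80 min | 80 min | 80 min | 80 min |

- winter (time / min: target / %, substrate / %): 5.00: 5, 77; 15.0: 16, 39; 25.0: 24, 19; 40.0: 24, 9; 60.0: 30, 3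
- summer (time / min: target / %, substrate / %): 5.00: 1, 79; 8.00: 3, 64; 15.0: 8, 39; 30.0: 13, 15; 60.0: 15, 4

(scatter of a reading: 1.5 percentage points)

- at the start none of the gas phase is in solution

* all flasks from highest to lowest amount of target, in percent of the substrate charged, at 80 min (Saturday's / Tuesday's / Friday's / Wednesday's / Monday's)
* the amount of target, in percent of the substrate charged of the flask you put first, at 80 min
* the amount of target, in percent of the substrate charged of the flask you put last, at 80 min

But the substrate readings do not follow the charge: after 15.0 min the winter run keeps 39% and the summer run 39%, so in these two runs the charge changes where substrate goes and not visibly how fast it leaves. By the last readings 3% and 4% remain, so I take those target fractions as close to what 80 min shows. The gas is held at the same 32 mM in both runs, so I suppose that a fixed supply of gas meets a demand that grows with the charge, and that the target's share of consumed substrate, its selectivity, falls accordingly. The simplest form of this has one over the target fraction rising in a straight line with the charge. Through the two readings, each with a scatter of 1.5 percentage points, that line gives a dilute-limit fraction of 36.6% and 0.326 M, the half-yield loading, the charge at which the target fraction is half its dilute-limit value. So I order the flasks by rising charge, Friday's, Tuesday's, Wednesday's, Saturday's, Monday's, and reckon Friday's at 31.8% and Monday's at 19.1%.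

The forecast gives Friday's > Tuesday's > Wednesday's > Saturday's > Monday's, the same order as mine, with 33.5% and 19.5%, above my figures, on the ground that “Yield falls steadily with loading”.

The flasks give Friday's > Tuesday's > Wednesday's > Saturday's > Monday's, with 32.3% in Friday's and 19.9% in Monday's.

    substrate → side product A (k = 6.07 × 10⁻⁴ s⁻¹)
    gas phase ⇌ dissolved gas, rate k2*(csat - [dissolved gas]) (kL = 0.00281 s⁻¹)
    substrate + target → side product B (k = 0.00258 M⁻¹ s⁻¹)
    substrate ⇌ dormant form (K = 0.968, k = 1.82 × 10⁻⁴ s⁻¹)
    substrate + dissolved gas → target (k = 0.0177 M⁻¹ s⁻¹)

In Friday's at 7.49 min substrate goes to side product A 1.7 times as fast as to target. At 80.0 min Friday's holds 55.3% of side product A against 32.3% of target, a ratio of 1.71. Dormant form, absent from my line, stands at 8.08% in Friday's and 8.57% in Monday's at that time, 0.5 points apart. The half-yield loading of 0.326 M gives 22.7% for Friday's flask charged at 0.20 M, and that flask holds 23.8%.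

The data were generated by integration for substances that don't exist; the scatter is artificial.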